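**Assumption:** the target has no stereocentre (it is achiral), so "single enantiomer" means the compound itself and no stereocontrol is needed. Ring A is numbered as the benzoate (C1 = CO2Me).

## Retrosynthetic overview

1. Target 11 ⇐ chelation-controlled cleavage of one ring-B ortho-OMe in benzophenone 10.
2. 10 ⇐ ketone-directed C–H hydroxylation of 8 at C3, the only C–H ortho to the ketone.
3. 8 ⇐ key aryl–C(=O) bond: the dithiane-masked acyl anion of aldehyde 3 is arylated with bromide 6 under Pd catalysis, then unmasked in the same pot.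
4. 3 ⇐ 3,5-dimethoxytoluene (ortho-lithiation/formylation); 6 ⇐ methyl 2,5-dimethoxybenzoate (bromination).
5. No ring is formed; both benzene rings come from the starting materials.

## Route

Step 1
Reactants: 1 3,5-dimethoxytoluene
Product: 3 2,6-dimethoxy-4-methylbenzaldehyde, via aryllithium 2 (not isolated)
Conditions: n-BuLi, TMEDA, THF, 0 °C → rt; DMF, −78 °C → rt; aq. HCl
Reagents that add atoms: N,N-dimethylformamide CN(C)C=O
Why: directed ortho-metalation occurs at the position flanked by both OMe groups, and formylation of the aryllithium with DMF gives the aldehyde.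

Step 2
Reactants: 3 2,6-dimethoxy-4-methylbenzaldehyde
Product: 4 2-(2,6-dimethoxy-4-methylphenyl)-1,3-dithiane
Conditions: HS(CH2)3SH, BF3·OEt2 (cat.), CH2Cl2, 0 °C → rt
Reagents that add atoms: propane-1,3-dithiol SCCCS
Why: Lewis-acid-catalysed dithioacetalisation converts the electrophilic formyl carbon into a masked acyl anion (Corey–Seebach umpolung).

Step 3
Reactants: 5 methyl 2,5-dimethoxybenzoate
Product: 6 methyl 4-bromo-2,5-dimethoxybenzoate
Conditions: Br2, AcOH, rt; recrystallise
Reagents that add atoms: bromine BrBr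
Why: electrophilic aromatic bromination goes mainly to C4 (ortho to 5-OMe, away from the ester), as is known for 2,5-dimethoxybenzoic acid and the aldehyde; the minor 6-bromo isomer is removed by crystallisation.

Step 4
Reactants: 4 2-(2,6-dimethoxy-4-methylphenyl)-1,3-dithiane; 6 methyl 4-bromo-2,5-dimethoxybenzoate
Product: 8 methyl 4-(2,6-dimethoxy-4-methylbenzoyl)-2,5-dimethoxybenzoate, via diaryl dithiane 7 (not isolated)
Conditions: [Pd(allyl)Cl]2 (2.5 mol%), NiXantphos (7.5 mol%), KN(SiMe3)2 (1.3 equiv), CPME, rt → 50 °C; then I2, NaHCO3, MeCN/H2O, 0 °C → rt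
Reagents that add atoms: water O
Why: Pd-catalysed deprotonative cross-coupling (direct arylation of a 2-aryl-1,3-dithiane) joins the acyl-anion carbon to the ester-activated aryl bromide, and iodine-mediated dithiane hydrolysis releases the ketone; the non-nucleophilic silylamide base spares the methyl ester.

Step 5
Reactants: 8 methyl 4-(2,6-dimethoxy-4-methylbenzoyl)-2,5-dimethoxybenzoate
Product: 10 methyl 4-(2,6-dimethoxy-4-methylbenzoyl)-3-hydroxy-2,5-dimethoxybenzoate, via aryl trifluoroacetate 9 (not isolated)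
Conditions: Pd(TFA)2 (10 mol%), K2S2O8 (2 equiv), TFA/TFAA (9:1), 50 °C; then H2O/MeOH, rt
Reagents that add atoms: trifluoroacetic acid OC(=O)C(F)(F)F
Why: ketone-directed Pd(II)/Pd(IV) ortho C–H oxygenation can only reach C3–H, because ring B has no ortho C–H and ring A's other ortho position carries OMe; the aryl trifluoroacetate hydrolyses on work-up.

Step 6
Reactants: 10 methyl 4-(2,6-dimethoxy-4-methylbenzoyl)-3-hydroxy-2,5-dimethoxybenzoate
Product: 11 Pseudocercone A (methyl 3-hydroxy-4-(2-hydroxy-6-methoxy-4-methylbenzoyl)-2,5-dimethoxybenzoate)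
Conditions: BCl3 (3 equiv), CH2Cl2, −78 → 0 °C; aq. HCl
Reagents that add atoms: none
Why: chelation-controlled Lewis-acid O-demethylation: the C3–O–B chelate holds the carbonyl oxygen away from the 5-OMe, so its remaining lone pair directs boron onto one of the two equivalent ring-B ortho-OMe groups, as in the known double ortho-demethylation of 2,2'-dimethoxybenzophenones.

## Compound list

1 | 3,5-dimethoxytoluene | Cc1cc(OC)cc(OC)c1 | starting material
2 | (2,6-dimethoxy-4-methylphenyl)lithium | [Li]c1c(OC)cc(C)cc1OC | intermediate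
3 | 2,6-dimethoxy-4-methylbenzaldehyde | COc1cc(C)cc(OC)c1C=O | intermediate
4 | 2-(2,6-dimethoxy-4-methylphenyl)-1,3-dithiane | COc1cc(C)cc(OC)c1C1SCCCS1 | intermediate
5 | methyl 2,5-dimethoxybenzoate | COC(=O)c1cc(OC)ccc1OC | starting material
6 | methyl 4-bromo-2,5-dimethoxybenzoate | COC(=O)c1cc(OC)c(Br)cc1OC | intermediate
7 | methyl 4-[2-(2,6-dimethoxy-4-methylphenyl)-1,3-dithian-2-yl]-2,5-dimethoxybenzoate | COC(=O)c1cc(OC)c(C2(c3c(OC)cc(C)cc3OC)SCCCS2)cc1OC | intermediate
8 | methyl 4-(2,6-dimethoxy-4-methylbenzoyl)-2,5-dimethoxybenzoate | COC(=O)c1cc(OC)c(C(=O)c2c(OC)cc(C)cc2OC)cc1OC | intermediate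
9 | methyl 4-(2,6-dimethoxy-4-methylbenzoyl)-2,5-dimethoxy-3-(trifluoroacetoxy)benzoate | COC(=O)c1cc(OC)c(C(=O)c2c(OC)cc(C)cc2OC)c(OC(=O)C(F)(F)F)c1OC | intermediate
10 | methyl 4-(2,6-dimethoxy-4-methylbenzoyl)-3-hydroxy-2,5-dimethoxybenzoate | COC(=O)c1cc(OC)c(C(=O)c2c(OC)cc(C)cc2OC)c(O)c1OC | intermediate
11 | Pseudocercone A | COC(=O)c1cc(OC)c(C(=O)c2c(O)cc(C)cc2OC)c(O)c1OC | target

## Summary

Total step count: 6. Longest linear sequence: 5 (steps 1, 2, 4, 5, 6); step 3 is a convergent side branch.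

**The three steps most likely to fail**

Step 4 (key coupling). The product is a tri-ortho-substituted diaryl dithiane: the twisted 2,6-dimethoxyaryl dithiane is less acidic than a simple 2-aryl dithiane, reductive elimination is crowded, and the anion may attack the ester. Fallback, setting out from 3 and 6 and coming back at 8: bromine–magnesium exchange on 6 (iPrMgCl·LiCl, THF, −30 °C, ester tolerated) gives methyl 4-(chloromagnesio)-2,5-dimethoxybenzoate F1. Its addition to aldehyde 3 gives the racemic carbinol methyl 4-[(2,6-dimethoxy-4-methylphenyl)(hydroxy)methyl]-2,5-dimethoxybenzoate F2. Oxidation with Dess–Martin periodinane or MnO2 then gives ketone 8.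

Step 5 (C–H hydroxylation). Competing ester-directed palladation at C6 or oxidative damage to the electron-rich ring B could erode the yield. Fallback, setting out from 8 and coming back at 10: condense 8 with MeONH2·HCl (pyridine, 90 °C) to the O-methyl oxime methyl 4-[(2,6-dimethoxy-4-methylphenyl)(methoxyimino)methyl]-2,5-dimethoxybenzoate F3 (E/Z mixture). The stronger N-donor then directs Pd(OAc)2/PhI(OAc)2 acetoxylation (AcOH/Ac2O) at C3, giving methyl 3-acetoxy-4-[(2,6-dimethoxy-4-methylphenyl)(methoxyimino)methyl]-2,5-dimethoxybenzoate F4. Acidic hydrolysis (aq. HCl/dioxane with paraformaldehyde as oxime acceptor) removes both the acetate and the oxime to give 10. Oxime formation and cleavage on this hindered ketone will need forcing conditions.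

Step 6 (selective demethylation). BCl3 could also cleave the 2-OMe (ester-chelated, next to the phenol) or the 5-OMe. Fallback, setting out from 3 and coming back at 11; it replaces the ring-B methyl ether to be removed with an isopropyl ether that BCl3 cleaves at −78 °C without touching any OMe:
- BCl3 (1.1 equiv, CH2Cl2, −78 °C) mono-demethylates 3 to 2-hydroxy-6-methoxy-4-methylbenzaldehyde F5.
- 2-Bromopropane/K2CO3/DMF gives 2-isopropoxy-6-methoxy-4-methylbenzaldehyde F6.
- Dithioacetalisation as in step 2 gives 2-(2-isopropoxy-6-methoxy-4-methylphenyl)-1,3-dithiane F7.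
- Coupling with 6 as in step 4 gives methyl 4-[2-(2-isopropoxy-6-methoxy-4-methylphenyl)-1,3-dithian-2-yl]-2,5-dimethoxybenzoate F8, unmasked in the same pot to methyl 4-(2-isopropoxy-6-methoxy-4-methylbenzoyl)-2,5-dimethoxybenzoate F9.
- Hydroxylation as in step 5 proceeds through methyl 4-(2-isopropoxy-6-methoxy-4-methylbenzoyl)-2,5-dimethoxy-3-(trifluoroacetoxy)benzoate F10 to methyl 3-hydroxy-4-(2-isopropoxy-6-methoxy-4-methylbenzoyl)-2,5-dimethoxybenzoate F11.
- BCl3 (CH2Cl2, −78 °C) removes only the isopropyl group to give 11.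

## Further compounds

F1 | step 4 | methyl 4-(chloromagnesio)-2,5-dimethoxybenzoate | COC(=O)c1cc(OC)c([Mg]Cl)cc1OC
F2 | step 4 | methyl 4-[(2,6-dimethoxy-4-methylphenyl)(hydroxy)methyl]-2,5-dimethoxybenzoate (racemic) | COC(=O)c1cc(OC)c(C(O)c2c(OC)cc(C)cc2OC)cc1OC
F3 | step 5 | methyl 4-[(2,6-dimethoxy-4-methylphenyl)(methoxyimino)methyl]-2,5-dimethoxybenzoate (E/Z mixture) | COC(=O)c1cc(OC)c(C(=NOC)c2c(OC)cc(C)cc2OC)cc1OC
F4 | step 5 | methyl 3-acetoxy-4-[(2,6-dimethoxy-4-methylphenyl)(methoxyimino)methyl]-2,5-dimethoxybenzoate (E/Z mixture) | COC(=O)c1cc(OC)c(C(=NOC)c2c(OC)cc(C)cc2OC)c(OC(C)=O)c1OC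
F5 | step 6 | 2-hydroxy-6-methoxy-4-methylbenzaldehyde | COc1cc(C)cc(O)c1C=O
F6 | step 6 | 2-isopropoxy-6-methoxy-4-methylbenzaldehyde | COc1cc(C)cc(OC(C)C)c1C=O
F7 | step 6 | 2-(2-isopropoxy-6-methoxy-4-methylphenyl)-1,3-dithiane | COc1cc(C)cc(OC(C)C)c1C1SCCCS1
F8 | step 6 | methyl 4-[2-(2-isopropoxy-6-methoxy-4-methylphenyl)-1,3-dithian-2-yl]-2,5-dimethoxybenzoate | COC(=O)c1cc(OC)c(C2(c3c(OC)cc(C)cc3OC(C)C)SCCCS2)cc1OC
F9 | step 6 | methyl 4-(2-isopropoxy-6-methoxy-4-methylbenzoyl)-2,5-dimethoxybenzoate | COC(=O)c1cc(OC)c(C(=O)c2c(OC)cc(C)cc2OC(C)C)cc1OC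
F10 | step 6 | methyl 4-(2-isopropoxy-6-methoxy-4-methylbenzoyl)-2,5-dimethoxy-3-(trifluoroacetoxy)benzoate | COC(=O)c1cc(OC)c(C(=O)c2c(OC)cc(C)cc2OC(C)C)c(OC(=O)C(F)(F)F)c1OC
F11 | step 6 | methyl 3-hydroxy-4-(2-isopropoxy-6-methoxy-4-methylbenzoyl)-2,5-dimethoxybenzoate | COC(=O)c1cc(OC)c(C(=O)c2c(OC)cc(C)cc2OC(C)C)c(O)c1OC
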